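## Retrosynthetic overview

- The C3 stereocentre is traced back to the exocyclic alkene of an (E)-α-benzylidene-β-benzyl lactone: hydrogenation with loss of both O-benzyl groups, then base equilibration to the trans lactone under control of C4.
- That alkene is cut by a Horner–Wadsworth–Emmons disconnection (O-benzylvanillin), and the C4 benzyl arm by copper-catalysed aryl-Grignard opening of a cyclopropane CH2. Both are run in one pot on a bicyclic α-phosphono lactone.
- Key step: the cyclopropane and the γ-lactone of that bicycle close together from (R)-epichlorohydrin and triethyl phosphonoacetate; the epoxide carbon becomes C4 of the target.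
- Ring order: both arenes are bought; cyclopropane and lactone form together (step 2); the cyclopropane is opened again (step 3); the lactone stays closed to the end.

Assumption: the SMILES is read as the trans-(3R,4R) lactone, and (R)-epichlorohydrin of at least 99% ee is used.

## Route

Step 1
Reactants: 1 5-bromo-2-methoxyphenol
Product: 2 2-(benzyloxy)-4-bromo-1-methoxybenzene
Conditions: BnBr (1.1 equiv), K2CO3 (1.5 equiv), DMF, rt, 12 h
Reagents that add atoms: benzyl bromide, BrCc1ccccc1
Why: Williamson ether synthesis masks the phenol so that the aryl bromide can later be turned into a Grignard reagent.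

Step 2
Reactants: 3 (R)-epichlorohydrin; 4 triethyl phosphonoacetate
Product: 8 diethyl [(1R,5S)-2-oxo-3-oxabicyclo[3.1.0]hexan-1-yl]phosphonate, via chlorohydrin alkoxide 5 (not isolated), via epoxy phosphonoester 6 (not isolated), via cyclopropylmethanol 7 (not isolated)
Conditions: NaOEt (1.1 equiv), EtOH, 0 °C to reflux, 16 h
Reagents that add atoms: none
Why: Proposed new method: the phosphonoacetate carbanion opens the epoxide of 3 at its CH2 end, the alkoxide displaces chloride to give epoxide 6, a second deprotonation closes the cyclopropane by 3-exo-tet attack with inversion at the epoxide CH (the bulky phosphoryl group going trans to the CH2O arm), and the alkoxide of 7 lactonises onto the cis ester, so the stereocentre of 3 becomes C5 of 8; the closest known reaction type is the dialkyl malonate (or sulfonylacetonitrile)–epichlorohydrin double alkylation–lactonisation that gives the analogous 1-substituted 3-oxabicyclo[3.1.0]hexan-2-ones.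

Step 3
Reactants: 2 2-(benzyloxy)-4-bromo-1-methoxybenzene; 8 diethyl [(1R,5S)-2-oxo-3-oxabicyclo[3.1.0]hexan-1-yl]phosphonate; 9 4-(benzyloxy)-3-methoxybenzaldehyde
Product: 12 (3E,4R)-4-[3-(benzyloxy)-4-methoxybenzyl]-3-[4-(benzyloxy)-3-methoxybenzylidene]dihydrofuran-2(3H)-one, via aryl Grignard 10 (not isolated), via magnesium phosphonoenolate 11 (not isolated)
Conditions: 2 (1.15 equiv), Mg, I2 (cat.), THF, 50 °C; add to 8 (1.0 equiv) and CuI (10 mol %), THF, −30 to 0 °C; then 9 (1.5 equiv), 0 °C to reflux; aq NH4Cl
Reagents that add atoms: none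
Why: Copper-catalysed homoconjugate (homo-Michael) addition of the aryl Grignard opens the doubly activated cyclopropane at its unsubstituted CH2 with cleavage of the C1–C6 bond, leaving the epichlorohydrin-derived stereocentre untouched, and the resulting magnesium phosphonoenolate undergoes Horner–Wadsworth–Emmons olefination with 9 to give mainly the E alkene (any Z isomer converges in step 4).

Step 4
Reactants: 12 (3E,4R)-4-[3-(benzyloxy)-4-methoxybenzyl]-3-[4-(benzyloxy)-3-methoxybenzylidene]dihydrofuran-2(3H)-one
Product: 14 (3R,4R)-3-(4-hydroxy-3-methoxybenzyl)-4-(3-hydroxy-4-methoxybenzyl)dihydrofuran-2(3H)-one, via cis-lactone 13 (not isolated)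
Conditions: H2 (1 atm), 10% Pd/C, EtOAc–EtOH, rt; filter; then DBU (3 equiv), MeCN, 70 °C, Ar; 1 M HCl work-up
Reagents that add atoms: none
Why: Heterogeneous hydrogenation adds H2 to the exocyclic alkene from the face opposite the C4 benzyl group and removes both benzyl ethers by hydrogenolysis to give the cis lactone, which DBU-mediated enolisation at C3 equilibrates to the thermodynamically preferred trans (3R,4R) isomer without touching C4.

## Compound list

1 | 5-bromo-2-methoxyphenol | COc1ccc(Br)cc1O | starting material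
2 | 2-(benzyloxy)-4-bromo-1-methoxybenzene | COc1ccc(Br)cc1OCc1ccccc1 | intermediate
3 | (R)-epichlorohydrin, (2R)-2-(chloromethyl)oxirane | ClC[C@H]1CO1 | starting material
4 | triethyl phosphonoacetate, ethyl 2-(diethoxyphosphoryl)acetate | CCOC(=O)CP(=O)(OCC)OCC | starting material
5 | ethyl (4R)-5-chloro-2-(diethoxyphosphoryl)-4-hydroxypentanoate (sodium alkoxide in the flask, both C2 epimers, not isolated) | CCOC(=O)C(P(=O)(OCC)OCC)C[C@@H](O)CCl | intermediate
6 | ethyl 2-(diethoxyphosphoryl)-3-[(2R)-oxiran-2-yl]propanoate (both C2 epimers, not isolated) | CCOC(=O)C(P(=O)(OCC)OCC)C[C@@H]1CO1 | intermediate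
7 | ethyl (1R,2S)-1-(diethoxyphosphoryl)-2-(hydroxymethyl)cyclopropane-1-carboxylate (sodium alkoxide in the flask, not isolated) | CCOC(=O)[C@@]1(P(=O)(OCC)OCC)C[C@H]1CO | intermediate
8 | diethyl [(1R,5S)-2-oxo-3-oxabicyclo[3.1.0]hexan-1-yl]phosphonate | CCOP(=O)(OCC)[C@]12C[C@H]1COC2=O | intermediate
9 | 4-(benzyloxy)-3-methoxybenzaldehyde (O-benzylvanillin) | COc1cc(C=O)ccc1OCc1ccccc1 | starting material
10 | [3-(benzyloxy)-4-methoxyphenyl]magnesium bromide (not isolated) | COc1ccc([Mg]Br)cc1OCc1ccccc1 | intermediate
11 | bromomagnesium (4S)-4-[3-(benzyloxy)-4-methoxybenzyl]-3-(diethoxyphosphoryl)-4,5-dihydrofuran-2-olate (not isolated) | COc1ccc(C[C@H]2COC(O[Mg]Br)=C2P(=O)(OCC)OCC)cc1OCc1ccccc1 | intermediate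
12 | (3E,4R)-4-[3-(benzyloxy)-4-methoxybenzyl]-3-[4-(benzyloxy)-3-methoxybenzylidene]dihydrofuran-2(3H)-one | COc1ccc(C[C@H]2COC(=O)/C2=C/c2ccc(OCc3ccccc3)c(OC)c2)cc1OCc1ccccc1 | intermediate
13 | (3S,4R)-3-(4-hydroxy-3-methoxybenzyl)-4-(3-hydroxy-4-methoxybenzyl)dihydrofuran-2(3H)-one (cis, not isolated) | COc1ccc(C[C@H]2COC(=O)[C@H]2Cc2ccc(O)c(OC)c2)cc1O | intermediate
14 | (3R,4R)-3-(4-hydroxy-3-methoxybenzyl)-4-(3-hydroxy-4-methoxybenzyl)dihydrofuran-2(3H)-one (trans) | COc1ccc(C[C@H]2COC(=O)[C@@H]2Cc2ccc(O)c(OC)c2)cc1O | target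

## Step count and risks

Total steps: 4. Longest linear sequence: 3 (steps 2, 3, 4; the branch through steps 1, 3, 4 is equally long).

The three steps most likely to fail are 2, 3 and 4.

**Step 2.** The ring closure may place the phosphoryl group cis to the CH2O arm, which then cannot lactonise and may close on phosphorus instead; alkoxide attack on phosphorus in 5 is a second risk. A small share of direct chloride displacement would also erode the ee. The fallback sets out from 3 and uses bought dimethyl malonate in place of 4 (NaOMe, MeOH, reflux), the established form of the same double ring closure. This gives methyl (1S,5R)-2-oxo-3-oxabicyclo[3.1.0]hexane-1-carboxylate F1. Opening with Grignard 10 and catalytic CuI gives methyl (3S,4R)-4-[3-(benzyloxy)-4-methoxybenzyl]-2-oxotetrahydrofuran-3-carboxylate F2. Krapcho dealkoxycarbonylation (LiCl, wet DMSO, 140 °C) gives (4R)-4-[3-(benzyloxy)-4-methoxybenzyl]dihydrofuran-2(3H)-one F3. Its lithium enolate (LiN(SiMe3)2, THF, −78 °C) adds to 9 to give the aldol adduct (3S,4R)-4-[3-(benzyloxy)-4-methoxybenzyl]-3-{[4-(benzyloxy)-3-methoxyphenyl](hydroxy)methyl}dihydrofuran-2(3H)-one F4 (both carbinol epimers). Dehydration (MsCl, Et3N, then DBU) comes back to the route at 12, two to three operations longer.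

**Step 3.** The magnesium phosphonoenolate 11 may olefinate the electron-rich aldehyde 9 sluggishly, and surplus Grignard consumes 9. The fallback sets out from 8 and 10 as before but quenches 11 with paraformaldehyde, whose olefination is fast. This gives (4R)-4-[3-(benzyloxy)-4-methoxybenzyl]-3-methylidenedihydrofuran-2(3H)-one F5. The second arene is then attached by a Heck reaction with bought 1-(benzyloxy)-4-iodo-2-methoxybenzene (Pd(OAc)2, KOAc, Bu4NCl, DMF, 80 °C; a mild acetate base to keep the alkene exocyclic), which comes back to the route at 12. If the copper-catalysed opening of 8 itself is at fault, the fallback to step 2 applies, since it avoids 8.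

**Step 4.** Pd may move the alkene into the ring before reduction, which would erase C4. The cis-to-trans equilibration may also stop short; about 9:1 is expected, with the cis isomer 13 removed by chromatography or crystallisation. The fallback sets out from 12 and reduces the enoate by electron transfer with Mg in MeOH. The Mg(OMe)2 formed in the flask equilibrates C3 while the phenols are still benzylated; acidification re-closes any ring-opened methyl ester. This gives (3R,4R)-3-[4-(benzyloxy)-3-methoxybenzyl]-4-[3-(benzyloxy)-4-methoxybenzyl]dihydrofuran-2(3H)-one F6. Hydrogenolysis (H2, Pd/C, EtOAc) then comes back to the route at 14.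

## Further compounds

F1 | step 2 | methyl (1S,5R)-2-oxo-3-oxabicyclo[3.1.0]hexane-1-carboxylate | COC(=O)[C@]12C[C@H]1COC2=O
F2 | step 2 | methyl (3S,4R)-4-[3-(benzyloxy)-4-methoxybenzyl]-2-oxotetrahydrofuran-3-carboxylate | COc1ccc(C[C@H]2COC(=O)[C@@H]2C(=O)OC)cc1OCc1ccccc1
F3 | step 2 | (4R)-4-[3-(benzyloxy)-4-methoxybenzyl]dihydrofuran-2(3H)-one | COc1ccc(C[C@H]2COC(=O)C2)cc1OCc1ccccc1
F4 | step 2 | (3S,4R)-4-[3-(benzyloxy)-4-methoxybenzyl]-3-{[4-(benzyloxy)-3-methoxyphenyl](hydroxy)methyl}dihydrofuran-2(3H)-one (both carbinol epimers) | COc1ccc(C[C@H]2COC(=O)[C@@H]2C(O)c2ccc(OCc3ccccc3)c(OC)c2)cc1OCc1ccccc1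
F5 | step 3 | (4R)-4-[3-(benzyloxy)-4-methoxybenzyl]-3-methylidenedihydrofuran-2(3H)-one | COc1ccc(C[C@H]2COC(=O)C2=C)cc1OCc1ccccc1
F6 | step 4 | (3R,4R)-3-[4-(benzyloxy)-3-methoxybenzyl]-4-[3-(benzyloxy)-4-methoxybenzyl]dihydrofuran-2(3H)-one | COc1ccc(C[C@H]2COC(=O)[C@@H]2Cc2ccc(OCc3ccccc3)c(OC)c2)cc1OCc1ccccc1
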